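**Retrosynthetic overview**
- The O-15 ester, the free C19 acid, the C8=C17 methylene, the C3 oxygen and the C18 methyl are late adjustments; they lead back to the trans-decalin keto ester 19 (C3 ketone, C4 ester, C8 dioxolane).
- The strategy rests on C10, the quaternary ring-fusion carbon shared by rings A and B (bonded to C1, C5, C9) that carries the angular methyl C20. C20 is taken from a C10=CH2 group on ring B, and the C1–C10 bond closes ring A onto a C1=C2–C3=O vinyl ketone by hydrogen-atom transfer and 6-endo radical addition (18 → 19).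
- Ring B is made first, from cyclohexane-1,3-dione: C5 by RAMP-hydrazone alkylation, the C9 chain by reductive alkylation with an aldehyde from (R)-citronellol (source of C13), C9 by ketalisation under equilibrium. Ring A is made second.
- The citronellol chain is cut back by one carbon, because only five carbons (C11–C15) lie between C9 and O-15.

Key step: step 14

Assumption: ring positions are in labdane numbering (C17 = methylene carbon on C8, C18 = methyl and C19 = carboxyl carbon on C4, C20 = methyl on C10). The RAMP azaenolate is assumed to follow its usual facial preference, which calls for RAMP (not SAMP) for the C5 configuration drawn.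

Step 1
Reactants: 1 (R)-citronellol
Product: 2 tert-butyl{[(3R)-3,7-dimethyloct-6-en-1-yl]oxy}diphenylsilane
Conditions: TBDPSCl, imidazole, DMF, rt
Reagents that add atoms: tert-butyl(chloro)diphenylsilane, CC(C)(C)[Si](Cl)(c1ccccc1)c1ccccc1
Why: Silyl ether formation at the primary alcohol (the future O-15); the tert-butyldiphenylsilyl group is chosen because it has to outlast the acidic ketal steps 10 and 18.

Step 2
Reactants: 2 silyl ether of citronellol
Product: 3 (4R)-6-[(tert-butyldiphenylsilyl)oxy]-4-methylhexanal
Conditions: O3, CH2Cl2, −78 °C; then PPh3, −78 °C → rt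
Reagents that add atoms: ozone, [O-][O+]=O
Why: Ozonolysis with reductive work-up cuts the trisubstituted alkene to the aldehyde; the methyl-bearing stereocentre is remote and untouched.

Step 3
Reactants: 3 six-carbon aldehyde
Product: 4 tert-butyl({(4R)-6-[(tert-butyldiphenylsilyl)oxy]-4-methylhex-1-en-1-yl}oxy)dimethylsilane (E/Z mixture)
Conditions: TBSOTf, Et3N, CH2Cl2, 0 °C → rt
Reagents that add atoms: tert-butyldimethylsilyl trifluoromethanesulfonate, CC(C)(C)[Si](C)(C)OS(=O)(=O)C(F)(F)F
Why: Soft enolisation and O-silylation give the aldehyde silyl enol ether, which marks the one carbon to be removed.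

Step 4
Reactants: 4 silyl enol ether
Product: 5 (3S)-5-[(tert-butyldiphenylsilyl)oxy]-3-methylpentanal
Conditions: O3, CH2Cl2, −78 °C; then Me2S, −78 °C → rt
Reagents that add atoms: ozone, [O-][O+]=O
Why: Ozonolysis of the enol ether double bond gives the aldehyde shortened by one carbon (C11 as CHO); the stereocentre is β to the carbonyl, cannot enolise, and changes descriptor only through the priority rules.

Step 5
Reactants: 6 cyclohexane-1,3-dione
Product: 7 1,4-dioxaspiro[4.5]decan-7-one
Conditions: ethylene glycol (1.1 equiv), TsOH·H2O (cat.), benzene, reflux, Dean–Stark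
Reagents that add atoms: ethane-1,2-diol, OCCO
Why: Acid-catalysed ketalisation of one carbonyl of the enolised dione: the hydroxyethyl enol ether formed first closes to the dioxolane, and one equivalent of glycol with removal of water stops at the mono-ketal.

Step 6
Reactants: 7 mono-ketal
Product: 8 (2R)-N-(1,4-dioxaspiro[4.5]decan-7-ylidene)-2-(methoxymethyl)pyrrolidin-1-amine (C=N geometry not fixed)
Conditions: RAMP, cyclohexane, reflux, water separator
Reagents that add atoms: (R)-1-amino-2-(methoxymethyl)pyrrolidine (RAMP), COC[C@H]1CCCN1N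
Why: Hydrazone condensation of the ketone with the chiral hydrazine; no stereocentre is formed.

Step 7
Reactants: 8 RAMP hydrazone
Product: 9 methyl 2-[(8R)-7-{[(2R)-2-(methoxymethyl)pyrrolidin-1-yl]imino}-1,4-dioxaspiro[4.5]decan-8-yl]acetate
Conditions: LDA, THF, 0 °C; then BrCH2CO2Me, −100 °C → −78 °C
Reagents that add atoms: methyl bromoacetate, COC(=O)CBr
Why: Chiral-hydrazone (azaenolate) alkylation: LDA metalates the less hindered α-CH2 remote from the ketal, and the lithium azaenolate, held rigid by chelation to the methoxymethyl group, is alkylated on one face, which sets C5 (R in 9).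

Step 8
Reactants: 9 alkylated hydrazone
Product: 11 methyl 2-[(1R)-2,4-dioxocyclohexyl]acetate, via keto ketal 10 (not isolated)
Conditions: O3, CH2Cl2, −78 °C; Me2S; then 1 M HCl, THF, rt
Reagents that add atoms: ozone, [O-][O+]=O; water, O
Why: Ozonolytic hydrazone cleavage frees the ketone without touching the new α-centre, and dilute acid then hydrolyses the β-keto ketal to the 1,3-dione, whose enolisation runs towards C9 and leaves C5 alone.

Step 9
Reactants: 11 4-substituted dione; 5 five-carbon aldehyde
Product: 13 methyl 2-{(1R)-3-[(3R)-5-[(tert-butyldiphenylsilyl)oxy]-3-methylpentyl]-2,4-dioxocyclohexyl}acetate, via alkylidene dione 12 (not isolated)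
Conditions: L-proline (cat.), Hantzsch ester, CH2Cl2, rt
Reagents that add atoms: none
Why: Three-component reductive alkylation: proline-catalysed Knoevenagel condensation at the acidic C9, then hydride transfer from the Hantzsch ester to the alkylidene dione, gives clean C-alkylation where an alkyl halide would mainly O-alkylate; C13 comes in with 5 and C9 is not yet a stereocentre.

Step 10
Reactants: 13 2,4-disubstituted dione
Product: 14 methyl 2-{(6S,8R)-6-[(3R)-5-[(tert-butyldiphenylsilyl)oxy]-3-methylpentyl]-7-oxo-1,4-dioxaspiro[4.5]decan-8-yl}acetate (C5 arm and C9 chain cis)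
Conditions: ethylene glycol, PPTS (cat.), benzene, reflux, Dean–Stark
Reagents that add atoms: ethane-1,2-diol, OCCO
Why: Acid-catalysed mono-ketalisation: the glycol goes to the C8 carbonyl (flanked by a CH2) and not to C10 (flanked by two branched carbons), and C9 is protonated within the reversible enol ether/dioxolane manifold, so the chain should settle equatorial and cis to the C5 arm while C5 is not part of that equilibrium.

Step 11
Reactants: 14 cis keto ketal
Product: 15 methyl 2-{(6S,8R)-6-[(3R)-5-[(tert-butyldiphenylsilyl)oxy]-3-methylpentyl]-7-methylidene-1,4-dioxaspiro[4.5]decan-8-yl}acetate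
Conditions: Zn, CH2Br2, TiCl4, THF/CH2Cl2, 0 °C → rt
Reagents that add atoms: dibromomethane, BrCBr
Why: Takai-type methylenation: the non-basic zinc–titanium methylene reagent olefinates the hindered, enolisable C10 ketone without epimerising C5 or C9 and leaves the ester and the dioxolane alone.

Step 12
Reactants: 15 methylene ester; 16 acrolein
Product: 17 methyl 3-hydroxy-2-{(6S,8R)-6-[(3R)-5-[(tert-butyldiphenylsilyl)oxy]-3-methylpentyl]-7-methylidene-1,4-dioxaspiro[4.5]decan-8-yl}pent-4-enoate (mixture at C3 and C4)
Conditions: LDA, THF, −78 °C; then acrolein, −78 °C; AcOH quench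
Reagents that add atoms: none
Why: Ester enolate aldol addition: the lithium enolate of the acetate arm adds 1,2 to acrolein at low temperature; C3 and C4 need no control, since C3 is oxidised next and C4 stays enolisable.

Step 13
Reactants: 17 aldol adduct
Product: 18 methyl 3-oxo-2-{(6S,8R)-6-[(3R)-5-[(tert-butyldiphenylsilyl)oxy]-3-methylpentyl]-7-methylidene-1,4-dioxaspiro[4.5]decan-8-yl}pent-4-enoate (C4 epimers and enol)
Conditions: Dess–Martin periodinane, CH2Cl2, 0 °C → rt
Reagents that add atoms: none
Why: Dess–Martin oxidation of the allylic alcohol gives the acryloyl β-keto ester under near-neutral conditions; it is prone to polymerise and is taken on at once.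

Step 14
Reactants: 18 ring B methylenecyclohexane with the vinyl ketone arm
Product: 19 trans-decalin keto ester (C3 ketone, C4 CO2Me, axial C20 methyl on C10, C8 dioxolane, equatorial C9 chain)
Conditions: Fe(acac)3, PhSiH3, EtOH/ethylene glycol, 60 °C, dilute
Reagents that add atoms: none
Why: An iron hydride formed from Fe(acac)3 and PhSiH3 in ethanol hands a hydrogen atom to the terminal carbon of the C10 methylene, which becomes C20 and leaves a tertiary, nucleophilic radical at C10; this radical adds to C1, the terminal carbon of the acryloyl group, and the C2 radical next to the ketone is reduced by divalent iron and protonated by the solvent, which returns the catalyst (closest known reaction type: the iron-hydride reductive coupling of unactivated alkenes with enones, run intramolecularly). Ring A closes in the 6-endo-trig mode through the C1–C10 bond, attack at C2 (5-exo) being polarity-mismatched. The only new stereocentre is C10, and the ring B chair controls it: the equatorial C5 tether can reach the face of the planar radical that lies syn to the axial H-5 and H-9 through a chair-like transition state, so C1 ends equatorial and the methyl axial, trans to H-5. The opposite face would give the cis-decalin and is screened by the axial oxygen of the C8 dioxolane. The step needs hydrogen transfer to one alkene only and closure faster than a second hydrogen transfer; the substrate secures the first because the 1,1-disubstituted C10 methylene is its only electron-rich alkene and the enone is a poor hydrogen-atom acceptor, and the second because the acceptor is tethered. C4 remains enolisable and is fixed in step 15.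

Step 15
Reactants: 19 trans-decalin keto ester
Product: 20 C4-methylated keto ester (equatorial C18 methyl, axial C19 CO2Me cis to C20)
Conditions: MeI, K2CO3, acetone, 40 °C
Reagents that add atoms: iodomethane, CI
Why: C-Alkylation of the β-keto ester enolate: iodomethane approaches C4 from the face opposite the axial C20 methyl, so the new methyl is equatorial and the ester axial, as in the target.

Step 16
Reactants: 20 methylated keto ester
Product: 21 C2=C3 enol triflate of 20
Conditions: KHMDS, THF, −78 °C; then PhNTf2, −78 °C → 0 °C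
Reagents that add atoms: N-phenylbis(trifluoromethanesulfonimide), O=S(=O)(N(c1ccccc1)S(=O)(=O)C(F)(F)F)C(F)(F)F
Why: Enolate triflation: the C3 ketone can enolise only towards C2, and the potassium enolate is trapped on oxygen.

Step 17
Reactants: 21 enol triflate
Product: 22 ring A saturated ester (C3 now CH2), C8 dioxolane retained
Conditions: H2 (1 atm), PtO2, NaHCO3, EtOAc, rt
Reagents that add atoms: none
Why: Catalytic hydrogenolysis of the enol triflate over platinum, with hydrogenation of the C2=C3 bond, turns the former ketone carbon into CH2; no other alkene is present and NaHCO3 takes up the triflic acid that would threaten the dioxolane.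

Step 18
Reactants: 22 ketal ester
Product: 23 C8 ketone
Conditions: 1 M HCl, THF, rt
Reagents that add atoms: water, O
Why: Acid-catalysed ketal hydrolysis frees the C8 ketone; C9 is now the only enolisable stereocentre and keeps, or under the acid regains, the equatorial side chain.

Step 19
Reactants: 23 C8 ketone
Product: 24 methyl (1R,4aS,5R,8aS)-5-[(3R)-5-[(tert-butyldiphenylsilyl)oxy]-3-methylpentyl]-1,4a-dimethyl-6-methylidenedecahydronaphthalene-1-carboxylate
Conditions: Ph3PCH3Br, KOtBu, toluene, rt → 80 °C
Reagents that add atoms: methyltriphenylphosphonium bromide, C[P+](c1ccccc1)(c1ccccc1)c1ccccc1.[Br-]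
Why: Wittig methylenation of the C8 ketone gives the exocyclic C8=C17 alkene; the hindered axial ester does not react and the basic ylide can only push C9 towards its stable configuration.

Step 20
Reactants: 24 methyl ester
Product: 25 (1R,4aS,5R,8aS)-5-[(3R)-5-[(tert-butyldiphenylsilyl)oxy]-3-methylpentyl]-1,4a-dimethyl-6-methylidenedecahydronaphthalene-1-carboxylic acid
Conditions: LiSPr, HMPA, rt; then 1 M HCl
Reagents that add atoms: none
Why: Nucleophilic demethylation (SN2 at the ester methyl by thiolate) frees the hindered axial C19 acid, which saponification would not reach, and spares the alkene and the silyl ether.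

Step 21
Reactants: 25 silyl ether acid
Product: 26 (1R,4aS,5R,8aS)-5-[(3R)-5-hydroxy-3-methylpentyl]-1,4a-dimethyl-6-methylidenedecahydronaphthalene-1-carboxylic acid
Conditions: TBAF, THF, rt; then dilute HCl
Reagents that add atoms: none
Why: Fluoride-induced desilylation frees the C15 alcohol.

Step 22
Reactants: 26 hydroxy acid; 27 (R)-2-methylbutanoic acid
Product: 28 (1R,4aS,5R,8aS)-1,4a-dimethyl-6-methylidene-5-[(3R)-3-methyl-5-{[(2R)-2-methylbutanoyl]oxy}pentyl]decahydronaphthalene-1-carboxylic acid (target)
Conditions: 27 premixed with DCC, CH2Cl2, 0 °C; then 26, DMAP (cat.), 0 °C → rt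
Reagents that add atoms: none
Why: Steglich esterification: the carbodiimide activates the unhindered acid 27, which acylates the primary C15 alcohol, while the neopentyl-type axial C19 acid is too hindered to be activated or to act as acyl donor; low temperature and catalytic DMAP keep the α-centre of the acyl group intact.

**Compound list**
1 | (R)-citronellol | C[C@H](CCC=C(C)C)CCO | starting material
2 | tert-butyl{[(3R)-3,7-dimethyloct-6-en-1-yl]oxy}diphenylsilane | C[C@H](CCC=C(C)C)CCO[Si](c1ccccc1)(c1ccccc1)C(C)(C)C | intermediate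
3 | (4R)-6-[(tert-butyldiphenylsilyl)oxy]-4-methylhexanal | C[C@H](CCC=O)CCO[Si](c1ccccc1)(c1ccccc1)C(C)(C)C | intermediate
4 | tert-butyl({(4R)-6-[(tert-butyldiphenylsilyl)oxy]-4-methylhex-1-en-1-yl}oxy)dimethylsilane (E/Z) | C[C@H](CCC=CO[Si](C)(C)C(C)(C)C)CCO[Si](c1ccccc1)(c1ccccc1)C(C)(C)C | intermediate
5 | (3S)-5-[(tert-butyldiphenylsilyl)oxy]-3-methylpentanal | C[C@H](CC=O)CCO[Si](c1ccccc1)(c1ccccc1)C(C)(C)C | intermediate
6 | cyclohexane-1,3-dione | O=C1CCCC(=O)C1 | starting material
7 | 1,4-dioxaspiro[4.5]decan-7-one | O=C1CCCC2(C1)OCCO2 | intermediate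
8 | (2R)-N-(1,4-dioxaspiro[4.5]decan-7-ylidene)-2-(methoxymethyl)pyrrolidin-1-amine | COC[C@H]1CCCN1N=C1CCCC2(C1)OCCO2 | intermediate
9 | methyl 2-[(8R)-7-{[(2R)-2-(methoxymethyl)pyrrolidin-1-yl]imino}-1,4-dioxaspiro[4.5]decan-8-yl]acetate | COC[C@H]1CCCN1N=C1[C@@H](CC(=O)OC)CCC2(C1)OCCO2 | intermediate
10 | methyl 2-[(8R)-7-oxo-1,4-dioxaspiro[4.5]decan-8-yl]acetate | O=C1[C@@H](CC(=O)OC)CCC2(C1)OCCO2 | intermediate
11 | methyl 2-[(1R)-2,4-dioxocyclohexyl]acetate | O=C1CC(=O)CC[C@@H]1CC(=O)OC | intermediate
12 | methyl 2-{(1R)-3-[(3R)-5-[(tert-butyldiphenylsilyl)oxy]-3-methylpentylidene]-2,4-dioxocyclohexyl}acetate | O=C1C(=CC[C@@H](C)CCO[Si](c2ccccc2)(c2ccccc2)C(C)(C)C)C(=O)CC[C@@H]1CC(=O)OC | intermediate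
13 | methyl 2-{(1R)-3-[(3R)-5-[(tert-butyldiphenylsilyl)oxy]-3-methylpentyl]-2,4-dioxocyclohexyl}acetate | O=C1C(CC[C@@H](C)CCO[Si](c2ccccc2)(c2ccccc2)C(C)(C)C)C(=O)CC[C@@H]1CC(=O)OC | intermediate
14 | methyl 2-{(6S,8R)-6-[(3R)-5-[(tert-butyldiphenylsilyl)oxy]-3-methylpentyl]-7-oxo-1,4-dioxaspiro[4.5]decan-8-yl}acetate | O=C1[C@@H](CC(=O)OC)CCC2(OCCO2)[C@H]1CC[C@@H](C)CCO[Si](c3ccccc3)(c3ccccc3)C(C)(C)C | intermediate
15 | methyl 2-{(6S,8R)-6-[(3R)-5-[(tert-butyldiphenylsilyl)oxy]-3-methylpentyl]-7-methylidene-1,4-dioxaspiro[4.5]decan-8-yl}acetate | C=C1[C@@H](CC(=O)OC)CCC2(OCCO2)[C@H]1CC[C@@H](C)CCO[Si](c3ccccc3)(c3ccccc3)C(C)(C)C | intermediate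
16 | acrolein | C=CC=O | starting material
17 | methyl 3-hydroxy-2-{(6S,8R)-6-[(3R)-5-[(tert-butyldiphenylsilyl)oxy]-3-methylpentyl]-7-methylidene-1,4-dioxaspiro[4.5]decan-8-yl}pent-4-enoate (C3/C4 mixture) | C=CC(O)C(C(=O)OC)[C@H]1CCC2(OCCO2)[C@@H](CC[C@@H](C)CCO[Si](c3ccccc3)(c3ccccc3)C(C)(C)C)C1=C | intermediate
18 | methyl 3-oxo-2-{(6S,8R)-6-[(3R)-5-[(tert-butyldiphenylsilyl)oxy]-3-methylpentyl]-7-methylidene-1,4-dioxaspiro[4.5]decan-8-yl}pent-4-enoate (C4 epimers) | C=CC(=O)C(C(=O)OC)[C@H]1CCC2(OCCO2)[C@@H](CC[C@@H](C)CCO[Si](c3ccccc3)(c3ccccc3)C(C)(C)C)C1=C | intermediate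
19 | trans-decalin keto ester: C3 ketone, C4 CO2Me (drawn equatorial, epimerisable), axial C20 methyl on C10 trans to H-5, C8 ethylene ketal, equatorial C9 (3R)-5-silyloxy-3-methylpentyl chain; C5, C9, C10 as in the target | O1CCOC12CC[C@H]3[C@@](C)(CCC(=O)[C@@H]3C(=O)OC)[C@@H]2CC[C@@H](C)CCO[Si](c4ccccc4)(c4ccccc4)C(C)(C)C | intermediate
20 | 19 with quaternary C4: equatorial methyl (C18), axial CO2Me (C19) cis to C20 | O1CCOC12CC[C@H]3[C@@](C)(CCC(=O)[C@@]3(C)C(=O)OC)[C@@H]2CC[C@@H](C)CCO[Si](c4ccccc4)(c4ccccc4)C(C)(C)C | intermediate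
21 | C2=C3 enol triflate of 20 | O1CCOC12CC[C@H]3[C@@](C)(CC=C(OS(=O)(=O)C(F)(F)F)[C@@]3(C)C(=O)OC)[C@@H]2CC[C@@H](C)CCO[Si](c4ccccc4)(c4ccccc4)C(C)(C)C | intermediate
22 | 3-deoxo ester with ring A saturated and C8 ethylene ketal | O1CCOC12CC[C@H]3[C@@](C)(CCC[C@@]3(C)C(=O)OC)[C@@H]2CC[C@@H](C)CCO[Si](c4ccccc4)(c4ccccc4)C(C)(C)C | intermediate
23 | C8 ketone of 22 (equatorial C9 chain) | O=C1CC[C@H]2[C@@](C)(CCC[C@@]2(C)C(=O)OC)[C@@H]1CC[C@@H](C)CCO[Si](c3ccccc3)(c3ccccc3)C(C)(C)C | intermediate
24 | methyl (1R,4aS,5R,8aS)-5-[(3R)-5-[(tert-butyldiphenylsilyl)oxy]-3-methylpentyl]-1,4a-dimethyl-6-methylidenedecahydronaphthalene-1-carboxylate | C=C1CC[C@H]2[C@@](C)(CCC[C@@]2(C)C(=O)OC)[C@@H]1CC[C@@H](C)CCO[Si](c3ccccc3)(c3ccccc3)C(C)(C)C | intermediate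
25 | (1R,4aS,5R,8aS)-5-[(3R)-5-[(tert-butyldiphenylsilyl)oxy]-3-methylpentyl]-1,4a-dimethyl-6-methylidenedecahydronaphthalene-1-carboxylic acid | C=C1CC[C@H]2[C@@](C)(CCC[C@@]2(C)C(=O)O)[C@@H]1CC[C@@H](C)CCO[Si](c3ccccc3)(c3ccccc3)C(C)(C)C | intermediate
26 | (1R,4aS,5R,8aS)-5-[(3R)-5-hydroxy-3-methylpentyl]-1,4a-dimethyl-6-methylidenedecahydronaphthalene-1-carboxylic acid | C=C1CC[C@H]2[C@@](C)(CCC[C@@]2(C)C(=O)O)[C@@H]1CC[C@@H](C)CCO | intermediate
27 | (R)-2-methylbutanoic acid | CC[C@@H](C)C(=O)O | starting material
28 | (1R,4aS,5R,8aS)-1,4a-dimethyl-6-methylidene-5-[(3R)-3-methyl-5-{[(2R)-2-methylbutanoyl]oxy}pentyl]decahydronaphthalene-1-carboxylic acid | C=C1CC[C@H]2[C@@](C)(CCC[C@@]2(C)C(=O)O)[C@@H]1CC[C@@H](C)CCOC(=O)[C@H](C)CC | target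

**Step count**
Total: 22 steps. Longest linear sequence: 18 steps (steps 5–22 from cyclohexane-1,3-dione; the citronellol branch, steps 1–4 then 9–22, is equally long).

**Steps most likely to fail**

1. Step 14 (key step). The C10 radical may take a second hydrogen atom before it closes (plain hydrogenation of the methylene), the acryloyl keto ester may oligomerise, or closure may occur on the axial face and give the cis-decalin. The fallback sets out from 15 and comes back at 19. The same iron hydride conditions (Fe(acac)3, PhSiH3, EtOH/ethylene glycol, 60 °C) are applied to 15 with an excess of N-methoxy-N-methylacrylamide. This intermolecular reductive coupling uses a stable acceptor in excess and should give the Weinreb amide ester F1, with C1 entering on the face away from the axial dioxolane oxygen. LDA (THF, −78 °C → 0 °C) then forms the enolate of the acetate arm, which acylates itself on the amide; the chelated tetrahedral intermediate prevents reversal and the regioisomeric closure, and work-up gives 19. Ring A is then closed at C3–C4 by a polar step, and the sensitive vinyl ketone 18 is never made.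

2. Step 10. Ketalisation may stop at the hydroxyethyl enol ether, may not distinguish the two carbonyls cleanly, or may erode C5 through acid-catalysed enolisation of the C10 ketone. The fallback sets out from 10 (isolated by leaving out the acid treatment in step 8) and comes back at 14; the dioxolane of 10 is kept throughout. LDA (THF, −78 °C) enolises 10 at the C9 methylene and aldehyde 5 is added to give the aldol adduct F2. MsCl/Et3N dehydrates it to the alkylidene ketone F3. Hydrogenation (H2, Pd/C, EtOAc) saturates the C9=C11 bond and gives 14; any C9 epimer formed alongside is corrected later at 23, where C9 is the only enolisable centre.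

3. Step 7. Metalation may take place on the ketal side and open the dioxolane, or facial control of the azaenolate may be incomplete. The fallback sets out from 7 and comes back at 10, and replaces the auxiliary by enamine catalysis. D-Proline-catalysed aldol addition of 7 to methyl glyoxylate (DMSO, rt), with the enamine forming on the side remote from the ketal, gives the hydroxy ester F4 with the ring centre set by the catalyst. Ac2O/pyridine gives the acetate F5. SmI2 (THF/MeOH, −78 °C) removes the α-acetoxy group of the ester and gives 10.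

**Further compounds**
F1 | step 14 | Weinreb amide ester: ring B of 15 with C10 bearing the C20 methyl and a 3-[methoxy(methyl)amino]-3-oxopropyl group (C1–C3), C5 CH2CO2Me arm intact | O1CCOC12CC[C@H](CC(=O)OC)[C@@](C)(CCC(=O)N(C)OC)[C@@H]2CC[C@@H](C)CCO[Si](c3ccccc3)(c3ccccc3)C(C)(C)C
F2 | step 10 | aldol adduct of 10 and 5 at C9 (mixture at C9 and C11) | O=C1[C@@H](CC(=O)OC)CCC2(OCCO2)C1C(O)C[C@@H](C)CCO[Si](c3ccccc3)(c3ccccc3)C(C)(C)C
F3 | step 10 | alkylidene ketone with C9=C11 double bond | O=C1[C@@H](CC(=O)OC)CCC2(OCCO2)C1=CC[C@@H](C)CCO[Si](c3ccccc3)(c3ccccc3)C(C)(C)C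
F4 | step 7 | methyl 2-hydroxy-2-(7-oxo-1,4-dioxaspiro[4.5]decan-8-yl)acetate (ring centre as in 10) | O=C1[C@@H](C(O)C(=O)OC)CCC2(C1)OCCO2
F5 | step 7 | methyl 2-acetoxy-2-(7-oxo-1,4-dioxaspiro[4.5]decan-8-yl)acetate (ring centre as in 10) | O=C1[C@@H](C(OC(C)=O)C(=O)OC)CCC2(C1)OCCO2
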